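The data stem from a simulated flask with constants of no real substance, noise included.

Late in Monday's run and Thursday's run the left-handed product stands level, 7.8% and 7.8% at 15.0 h, though the solid reagent charged differs, 0.95 M against 1.6 M. Dividing by the time gives 0.00520 /h of the charge: the mean draw, the product made per hour averaged from the start. It replaces a curve with a short lag by a line, and the error is small: at 8.00 h the line says 4.16%, and the readings 3.3% and 4.5% lie on either side of it.

all flasks: left-handed substrate 0.30 M; right-handed substrate 0.30 M; racemization catalyst 1.5 mM
- Monday's: solid reagent 0.95 M; run made earlier
- Thursday's: solid reagent 1.6 M; run made earlier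
- midnight: solid reagent 0.900 M; time 20 h
- dawn: solid reagent 2.50 M; time 20 h

Monday's run (percent of the left-handed substrate and right-handed substrate together charged)

| time / h | right-handed substrate / % | left-handed substrate / % | left-handed product / % |
|---|---|---|---|
| 3.00 | 49.5 | 50.2 | 0.8 |
| 6.00 | 49.4 | 48.3 | 2.3 |
| 8.00 | 49.7 | 46.3 | 3.3 |
| 12.0 | 49.7 | 44.4 | 6.2 |
| 15.0 | 48.9 | 44.1 | 7.8 |

Thursday's run (percent of the left-handed substrate and right-handed substrate together charged)

| time / h | right-handed substrate / % | left-handed substrate / % | left-handed product / % |
|---|---|---|---|
| 3.00 | 49.5 | 49.1 | 1.3 |
| 6.00 | 49.6 | 47.8 | 2.0 |
| 8.00 | 49.8 | 46.5 | 4.5 |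
| 12.0 | 49.6 | 44.9 | 6.5 |
| 15.0 | 49.2 | 43.5 | 7.8 |

- which one finishes higher in excess of right-handed substrate over left-handed substrate among what is left of the two ("neither" within 2 percentage points) (midnight / dawn / neither)
- excess of right-handed substrate over left-handed substrate among what is left of the two at the end, midnight
- excess of right-handed substrate over left-handed substrate among what is left of the two at the end, dawn

- partner is single-handed; left-handed substrate and right-handed substrate are mirror images of each other, charged as a racemate, each of them at the stated concentration
- solid, in amounts per volume of the solution: solid reagent
- at the start none of the solid reagent is in solution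
- an excess is below zero if the other one leads
- the handed part of partner does not stay in what it makes, so the products of the two hands are mirror images too

Over 20 h the mean draw makes 10.4% of the charge. In the midnight flask that takes 6.93% of the solid reagent, so I expect solid to stand in both flasks and the two to run alike.

This is a kinetic resolution, and two versions of it go in the head. With racemization stopped, right-handed substrate stays at 0.5 of the charge and left-handed substrate pays for the product, so the excess is 11.6%. With racemization instant, the excess is nil.

The right-handed readings place the flask between these. By 15.0 h they show a loss of 0.950% of the charge, with a scatter of 0.5 percentage points on each reading. I take this loss as transfer to the left-handed substrate through the racemization catalyst. I assume the transfer follows the gap between the hands, which rises along the line, so I let it grow with the square of time, to 1.69%. Each part transferred comes off one side and goes onto the other, so I reckon 7.84% for each flask.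

The forecast says neither, with midnight at 8.4% (6.8% to 10%) and dawn at 8.5% (7% to 10.2%), on the ground “so rate doesn't depend on loading”. Its midnight figure stands above mine.

The simulation gives neither, with midnight at 8.89% and dawn at 8.89%.

    left-handed substrate + racemization catalyst ⇌ right-handed substrate + racemization catalyst, rate k1*[racemization catalyst]*[left-handed substrate] forward; the back reaction follows from the equilibrium constant (k = 210 /M/h)
    solid reagent ⇌ partner, rate k2*(cs2 - [partner]) while solid is left; crystals form when [partner] > cs2 (solubility = 43.0 mM, k = 0.320 /h)
    partner + left-handed substrate → left-handed product (k = 0.440 /M/h)
    2 racemization catalyst ⇌ resting dimer, settled at all times (K = 1.00 × 10⁵ /M)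
    partner + right-handed substrate → right-handed product (k = 0.00500 /M/h)

At 20.0 h the midnight flask still holds 89.1% of its own solid reagent and the dawn flask 96.1%, each with 10.9% left-handed product against the 10.4% of the mean draw. Carried to the dawn flask read at 3.0 d, the mean draw gives 37.4% of the charge as product, and that flask holds 35.7% left-handed product.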